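**Retrosynthetic overview**

1. The target is numbered as 6-oxabicyclo[3.2.2]non-3-ene-2,7-dione: C1 bridgehead CH, C2 ketone, C3(allyl)=C4, C5 C(OMe), O6, C7 lactone C=O, C8 CH–Ar, C9 CH–Me. The last disconnection takes O6 out of the C5–O6–C7 acylal (Baeyer–Villiger retron), leaving a bicyclo[3.2.1]oct-3-ene-2,8-dione with the old C7 as bridging ketone.
2. Enabling feature: C1–H lies between the C2 ketone and the C7 carbonyl (a 1,3-dicarbonyl), and C1 is the only enolisable α-carbon of the five-membered ring C7–C1–C8–C9–C5 because C5 is fully substituted. The C1–C2 bond is therefore an enolate acylation by an acyl group held on C5 through the cis C3=C4 alkene; it closes the six-membered carbocycle C1–C2–C3–C4–C5–C7.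
3. Key disconnection: C1–C2 and C8–aryl in one operation. Conjugate addition of the arylmagnesium reagent to a 5,5-disubstituted cyclopentenone creates the C1 enolate regiospecifically, and this enolate is acylated by the (Z)-Weinreb enamide arm.
4. The cyclopentenone comes from (S)-4-silyloxycyclopent-2-enone. Its five ring carbons become C7, C5, C9, C8 and C1, and its single stereocentre is relayed (methyl trans to OSi, oxygen anti to methyl, aryl anti to methyl) and then erased. The Z-arm comes from ozonolysis and a Still–Gennari-type olefination.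
5. Ring order: five-membered ring (purchased) → six-membered carbocycle (key step, bicyclo[3.2.1]) → lactone ring by oxygen insertion (6-oxabicyclo[3.2.2]).

Key step: step 10

Remark: the (S)-enantiomer of 4-(tert-butyldimethylsilyloxy)cyclopent-2-en-1-one and a THF solution of (3,4,5-trimethoxyphenyl)magnesium bromide are taken as purchasable.

**Route**

Step 1
Reactants: 1 2-bromo-N-methoxy-N-methylacetamide; 2 tris(2,2,2-trifluoroethyl) phosphite
Product: 3 bis(2,2,2-trifluoroethyl) {2-[methoxy(methyl)amino]-2-oxoethyl}phosphonate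
Conditions: neat, 150 °C, CF3CH2Br distilled off
Reagents that add atoms: none
Why: A Michaelis–Arbuzov reaction of the α-bromo amide, driven by loss of the volatile bromide, should give the Still–Gennari-type phosphonate that already carries the Weinreb amide.

Step 2
Reactants: 3 bis(2,2,2-trifluoroethyl) {2-[methoxy(methyl)amino]-2-oxoethyl}phosphonate
Product: 4 bis(2,2,2-trifluoroethyl) {1-[methoxy(methyl)amino]-1-oxopent-4-en-2-yl}phosphonate (racemic)
Conditions: NaH, THF, 0 °C; allyl bromide, 0 °C → rt
Reagents that add atoms: allyl bromide, C=CCBr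
Why: C-Alkylation of the doubly stabilised phosphonate carbanion is standard for Horner–Wadsworth–Emmons reagents; the new stereocentre is racemic and becomes sp2 in step 8.

Step 3
Reactants: 5 (S)-4-[(tert-butyldimethylsilyl)oxy]cyclopent-2-en-1-one
Product: 6 (S)-4-[(tert-butyldimethylsilyl)oxy]-2-iodocyclopent-2-en-1-one
Conditions: iodine, pyridine, CH2Cl2, 0 °C → rt
Reagents that add atoms: iodine, [I][I]
Why: Pyridine-mediated α-iodination of the enone (addition–iodination–elimination, Baylis–Hillman-type mechanism) arms C2 for cross-coupling and leaves the silyloxy stereocentre untouched.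

Step 4
Reactants: 6 (S)-4-[(tert-butyldimethylsilyl)oxy]-2-iodocyclopent-2-en-1-one
Product: 7 (S)-4-[(tert-butyldimethylsilyl)oxy]-2-ethenylcyclopent-2-en-1-one
Conditions: tributyl(ethenyl)stannane, PdCl2(PhCN)2 (cat.), AsPh3, CuI, NMP, rt; used at once
Reagents that add atoms: tributyl(ethenyl)stannane, C=C[Sn](CCCC)(CCCC)CCCC
Why: Stille coupling of an α-iodoenone is well precedented and installs a vinyl group that later becomes the aldehyde carbon; immediate use avoids Diels–Alder dimerisation of the cross-conjugated dienone.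

Step 5
Reactants: 7 (S)-4-[(tert-butyldimethylsilyl)oxy]-2-ethenylcyclopent-2-en-1-one
Product: 10 (2S,3R,4S)-4-[(tert-butyldimethylsilyl)oxy]-2-ethenyl-2-hydroxy-3-methylcyclopentan-1-one, via trimethylsilyl dienol ether 8 (not isolated), via silyloxy epoxide 9 (not isolated)
Conditions: MeMgBr, CuBr·SMe2 (cat.), TMSCl, THF, −78 °C; pentane extraction; DMDO, acetone–CH2Cl2, −78 → 0 °C; aq. citric acid
Reagents that add atoms: methylmagnesium bromide, C[Mg]Br; dimethyldioxirane, CC1(C)OO1
Why: Copper-catalysed, TMSCl-assisted conjugate addition should place methyl trans to the silyloxy group and trap a single enolate regioisomer, and Rubottom oxidation then delivers oxygen to the enol ether face anti to the new methyl group, so the tertiary hydroxyl is trans and the vinyl group cis to methyl.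

Step 6
Reactants: 10 (2S,3R,4S)-4-[(tert-butyldimethylsilyl)oxy]-2-ethenyl-2-hydroxy-3-methylcyclopentan-1-one
Product: 11 (2S,3R,4S)-4-[(tert-butyldimethylsilyl)oxy]-2-ethenyl-2-methoxy-3-methylcyclopentan-1-one
Conditions: MeOTf, 2,6-di-tert-butyl-4-methylpyridine, CH2Cl2, 40 °C
Reagents that add atoms: methyl trifluoromethanesulfonate, COS(=O)(=O)C(F)(F)F
Why: O-Methylation of the hindered tertiary alcohol under non-basic conditions should avoid β-elimination of the silyloxy group and α-ketol rearrangement.

Step 7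
Reactants: 11 (2S,3R,4S)-4-[(tert-butyldimethylsilyl)oxy]-2-ethenyl-2-methoxy-3-methylcyclopentan-1-one
Product: 13 (1R,2R,3S)-3-[(tert-butyldimethylsilyl)oxy]-1-methoxy-2-methyl-5-oxocyclopentane-1-carbaldehyde, via secondary ozonide 12 (not isolated)
Conditions: O3, CH2Cl2, −78 °C; Me2S, −78 °C → rt
Reagents that add atoms: ozone, [O-][O+]=O
Why: Ozonolysis of the only C=C bond gives the non-enolisable α-methoxy aldehyde under anhydrous, neutral conditions that should not deformylate the β-keto aldehyde.

Step 8
Reactants: 13 (1R,2R,3S)-3-[(tert-butyldimethylsilyl)oxy]-1-methoxy-2-methyl-5-oxocyclopentane-1-carbaldehyde; 4 bis(2,2,2-trifluoroethyl) {1-[methoxy(methyl)amino]-1-oxopent-4-en-2-yl}phosphonate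
Product: 14 (2Z)-2-({(1S,2R,3S)-3-[(tert-butyldimethylsilyl)oxy]-1-methoxy-2-methyl-5-oxocyclopentyl}methylidene)-N-methoxy-N-methylpent-4-enamide
Conditions: 4, KN(SiMe3)2, 18-crown-6, THF, −78 °C; then 13, −78 °C
Reagents that add atoms: none
Why: A Still–Gennari-type Horner–Wadsworth–Emmons olefination (trifluoroethyl phosphonate, dissociated potassium base) should form the trisubstituted alkene under kinetic control with the ring cis to the amide, the aldehyde reacting in preference to the hindered ketone.

Step 9
Reactants: 14 (2Z)-2-({(1S,2R,3S)-3-[(tert-butyldimethylsilyl)oxy]-1-methoxy-2-methyl-5-oxocyclopentyl}methylidene)-N-methoxy-N-methylpent-4-enamide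
Product: 15 (2Z)-N-methoxy-2-{[(1R,2R)-1-methoxy-2-methyl-5-oxocyclopent-3-en-1-yl]methylidene}-N-methylpent-4-enamide
Conditions: DBU, CH2Cl2, 0 °C → rt
Reagents that add atoms: none
Why: E1cB elimination of silanolate from the β-silyloxy ketone unveils the enone and erases the controlling stereocentre once it has set the methyl and methoxy centres.

Step 10
Reactants: 15 (2Z)-N-methoxy-2-{[(1R,2R)-1-methoxy-2-methyl-5-oxocyclopent-3-en-1-yl]methylidene}-N-methylpent-4-enamide; 16 (3,4,5-trimethoxyphenyl)magnesium bromide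
Product: 19 (1R,5R,6R,7R)-5-methoxy-6-methyl-3-(prop-2-en-1-yl)-7-(3,4,5-trimethoxyphenyl)bicyclo[3.2.1]oct-3-ene-2,8-dione, via bromomagnesium enolate 17 (not isolated), via tetrahedral hemiaminal adduct 18 (not isolated)
Conditions: 16 (slow addition), CuBr·SMe2 (cat.), THF, −78 °C, then → rt; aq. NH4Cl
Reagents that add atoms: none
Why: A catalytic arylcopper species from 16 and CuBr·SMe2 adds 1,4 to the enone of 15; the bromomagnesium enolate 17 can only be the one toward the former enone α-carbon because the other α-carbon is quaternary, and on warming its carbon attacks the Weinreb amide carbonyl to give the chelated tetrahedral adduct 18, which collapses to the ketone only at the aqueous quench. The closest known reaction type is the tandem copper-mediated conjugate addition–intramolecular Claisen (Dieckmann-type) acylation, used here in the α,α′-annulation geometry by which cyclopentanone enolates give bicyclo[3.2.1]octan-8-ones. One ring is closed, the six-membered carbocycle of the bicyclo[3.2.1]octene, by 6-(enolendo)-exo-trig attack of the enolate carbon on the amide carbonyl. The aryl-bearing carbon is set by substrate control, the nucleophile entering anti to the adjacent methyl group and away from the alkenyl arm on the quaternary carbon; the new bridgehead carbon is fixed by the tether, which reaches the enolate only from its own face (anti to aryl). The step needs 1,4- over 1,2-addition, no reaction at the enamide and no cleavage of the non-enolisable β-diketone: copper catalysis at low temperature, the poor acceptor character of the α-branched Weinreb enamide, and the stability of 18 (no alkoxide is released, so no retro-Claisen and no second addition) should secure these, while O-acylation is reversible and returns to 17.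

Step 11
Reactants: 19 (1R,5R,6R,7R)-5-methoxy-6-methyl-3-(prop-2-en-1-yl)-7-(3,4,5-trimethoxyphenyl)bicyclo[3.2.1]oct-3-ene-2,8-dione
Product: 20 (1R,5S,8R,9R)-5-methoxy-9-methyl-3-(prop-2-en-1-yl)-8-(3,4,5-trimethoxyphenyl)-6-oxabicyclo[3.2.2]non-3-ene-2,7-dione
Conditions: mCPBA, NaHCO3, CH2Cl2, 0 °C
Reagents that add atoms: 3-chloroperoxybenzoic acid, OOC(=O)c1cccc(Cl)c1
Why: In this Baeyer–Villiger oxidation the strained, non-conjugated bridging ketone should react before the enone carbonyl, and the tertiary methoxy- and vinyl-substituted bridgehead should migrate with retention rather than the α-acyl CH, which puts oxygen between C(OMe) and C=O; the electron-poor enone alkene and the monosubstituted allyl alkene are slow toward the buffered peracid.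

**Compound list**

1 | 2-bromo-N-methoxy-N-methylacetamide | BrCC(=O)N(C)OC | starting material
2 | tris(2,2,2-trifluoroethyl) phosphite | FC(F)(F)COP(OCC(F)(F)F)OCC(F)(F)F | starting material
3 | bis(2,2,2-trifluoroethyl) {2-[methoxy(methyl)amino]-2-oxoethyl}phosphonate | CON(C)C(=O)CP(=O)(OCC(F)(F)F)OCC(F)(F)F | intermediate
4 | bis(2,2,2-trifluoroethyl) {1-[methoxy(methyl)amino]-1-oxopent-4-en-2-yl}phosphonate (racemic) | CON(C)C(=O)C(CC=C)P(=O)(OCC(F)(F)F)OCC(F)(F)F | intermediate
5 | (S)-4-[(tert-butyldimethylsilyl)oxy]cyclopent-2-en-1-one | O=C1C[C@H](O[Si](C)(C)C(C)(C)C)C=C1 | starting material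
6 | (S)-4-[(tert-butyldimethylsilyl)oxy]-2-iodocyclopent-2-en-1-one | O=C1C[C@H](O[Si](C)(C)C(C)(C)C)C=C1I | intermediate
7 | (S)-4-[(tert-butyldimethylsilyl)oxy]-2-ethenylcyclopent-2-en-1-one | O=C1C[C@H](O[Si](C)(C)C(C)(C)C)C=C1C=C | intermediate
8 | (3S,4S)-4-[(tert-butyldimethylsilyl)oxy]-2-ethenyl-3-methyl-1-[(trimethylsilyl)oxy]cyclopent-1-ene (methyl trans to OSi) | C=CC1=C(O[Si](C)(C)C)C[C@H](O[Si](C)(C)C(C)(C)C)[C@H]1C | intermediate
9 | epoxide of the enol ether bond of 8, oxygen on the face opposite the methyl group (5-ethenyl-4-methyl-3-(tert-butyldimethylsilyloxy)-1-(trimethylsilyloxy)-6-oxabicyclo[3.1.0]hexane) | C=C[C@@]1(O2)[C@@]2(O[Si](C)(C)C)C[C@H](O[Si](C)(C)C(C)(C)C)[C@H]1C | intermediate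
10 | (2S,3R,4S)-4-[(tert-butyldimethylsilyl)oxy]-2-ethenyl-2-hydroxy-3-methylcyclopentan-1-one | C=C[C@@]1(O)C(=O)C[C@H](O[Si](C)(C)C(C)(C)C)[C@H]1C | intermediate
11 | (2S,3R,4S)-4-[(tert-butyldimethylsilyl)oxy]-2-ethenyl-2-methoxy-3-methylcyclopentan-1-one | C=C[C@@]1(OC)C(=O)C[C@H](O[Si](C)(C)C(C)(C)C)[C@H]1C | intermediate
12 | secondary ozonide of 11 (1,2,4-trioxolan-3-yl in place of ethenyl; ring stereocentres as in 11, trioxolane carbon unassigned) | O1COOC1[C@@]2(OC)C(=O)C[C@H](O[Si](C)(C)C(C)(C)C)[C@H]2C | intermediate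
13 | (1R,2R,3S)-3-[(tert-butyldimethylsilyl)oxy]-1-methoxy-2-methyl-5-oxocyclopentane-1-carbaldehyde | O=C[C@@]1(OC)C(=O)C[C@H](O[Si](C)(C)C(C)(C)C)[C@H]1C | intermediate
14 | (2Z)-2-({(1S,2R,3S)-3-[(tert-butyldimethylsilyl)oxy]-1-methoxy-2-methyl-5-oxocyclopentyl}methylidene)-N-methoxy-N-methylpent-4-enamide | C=CC/C(=C/[C@@]1(OC)C(=O)C[C@H](O[Si](C)(C)C(C)(C)C)[C@H]1C)C(=O)N(C)OC | intermediate
15 | (2Z)-N-methoxy-2-{[(1R,2R)-1-methoxy-2-methyl-5-oxocyclopent-3-en-1-yl]methylidene}-N-methylpent-4-enamide | C=CC/C(=C/[C@@]1(OC)C(=O)C=C[C@H]1C)C(=O)N(C)OC | intermediate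
16 | (3,4,5-trimethoxyphenyl)magnesium bromide | COc1cc([Mg]Br)cc(OC)c1OC | starting material
17 | bromomagnesium enolate of the conjugate adduct of 15 (aryl trans to methyl, enolate toward the aryl-bearing carbon) | C=CC/C(=C/[C@@]1(OC)C(O[Mg]Br)=C[C@H](c2cc(OC)c(OC)c(OC)c2)[C@H]1C)C(=O)N(C)OC | intermediate
18 | bromomagnesium alkoxide of the N-methoxy-N-methyl hemiaminal at C2 of the bicyclo[3.2.1]oct-3-en-8-one (hemiaminal carbon unassigned) | C=CCC1=C[C@@]2(OC)C(=O)[C@@H](C1(O[Mg]Br)N(C)OC)[C@H](c1cc(OC)c(OC)c(OC)c1)[C@H]2C | intermediate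
19 | (1R,5R,6R,7R)-5-methoxy-6-methyl-3-(prop-2-en-1-yl)-7-(3,4,5-trimethoxyphenyl)bicyclo[3.2.1]oct-3-ene-2,8-dione | C=CCC1=C[C@@]2(OC)C(=O)[C@@H](C1=O)[C@H](c1cc(OC)c(OC)c(OC)c1)[C@H]2C | intermediate
20 | (1R,5S,8R,9R)-5-methoxy-9-methyl-3-(prop-2-en-1-yl)-8-(3,4,5-trimethoxyphenyl)-6-oxabicyclo[3.2.2]non-3-ene-2,7-dione | C=CCC1=C[C@@]2(OC)OC(=O)[C@@H](C1=O)[C@H](c1cc(OC)c(OC)c(OC)c1)[C@H]2C | target

**Step count and risks**

Total step count: 11 (steps 1–2 make the olefination reagent 4; steps 3–11 are the main line). Longest linear sequence: 9 steps (5 → 20).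

Steps most likely to fail:

Step 10. The magnesium enolate may be too unreactive toward the hindered, conjugated amide, so that conjugate addition occurs without ring closure, or free Grignard reagent may add 1,2. The fallback sets out from 15 and separates the two events. A Hayashi–Miyaura 1,4-addition of (3,4,5-trimethoxyphenyl)boronic acid ([Rh(cod)OH]2, dioxane–H2O, 50 °C) should stop at (2Z)-N-methoxy-2-{[(1R,2R,3S)-1-methoxy-2-methyl-5-oxo-3-(3,4,5-trimethoxyphenyl)cyclopentyl]methylidene}-N-methylpent-4-enamide F1, with the aryl group again anti to methyl. F1 is then deprotonated at its only enolisable α-carbon with LiN(SiMe3)2 (THF, −78 → 0 °C), and the more nucleophilic lithium enolate should close onto the Weinreb amide. The route is rejoined at 19.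

Step 8. Addition to the neopentyl-type aldehyde may be slow, Z-selectivity may erode, and the base may eliminate the silyloxy group first. The fallback sets out from 13. A Stork–Zhao olefination with (1-iodobut-3-en-1-ylidene)triphenylphosphorane F2 (made in the flask from (but-3-en-1-yl)triphenylphosphonium bromide, NaN(SiMe3)2 and iodine; THF, −78 °C) should give (2R,3R,4S)-4-[(tert-butyldimethylsilyl)oxy]-2-[(1Z)-2-iodopenta-1,4-dien-1-yl]-2-methoxy-3-methylcyclopentan-1-one F3. Aminocarbonylation (Pd(OAc)2, Xantphos, CO 1 atm, MeNHOMe·HCl, Et3N, toluene, 80 °C) then replaces iodine by the Weinreb amide with retention of alkene geometry. The route is rejoined at 14.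

Step 11. Oxidation may occur at the wrong site (enone carbonyl or allyl alkene), or the bridged acylal may lose methanol under the acidic by-product in the final step. The fallback sets out from 14 and moves the oxygen insertion to the monocyclic stage, where there is a single ketone. Baeyer–Villiger oxidation (mCPBA, NaHCO3, CH2Cl2) should give (2Z)-2-({(2R,3R,4S)-4-[(tert-butyldimethylsilyl)oxy]-2-methoxy-3-methyl-6-oxooxan-2-yl}methylidene)-N-methoxy-N-methylpent-4-enamide F4. DBU then eliminates silanol to give (2Z)-N-methoxy-2-{[(2S,3R)-2-methoxy-3-methyl-6-oxo-3,6-dihydro-2H-pyran-2-yl]methylidene}-N-methylpent-4-enamide F5. The copper-catalysed conjugate arylation with 16, followed by acylation of the lactone enolate by the Weinreb amide, makes the same ring-closing bond as a non-oxidative last step. The route is rejoined at 20.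

Further compounds
F1 | step 10 | (2Z)-N-methoxy-2-{[(1R,2R,3S)-1-methoxy-2-methyl-5-oxo-3-(3,4,5-trimethoxyphenyl)cyclopentyl]methylidene}-N-methylpent-4-enamide | C=CC/C(=C/[C@@]1(OC)C(=O)C[C@H](c2cc(OC)c(OC)c(OC)c2)[C@H]1C)C(=O)N(C)OC
F2 | step 8 | (1-iodobut-3-en-1-ylidene)triphenylphosphorane | C=CCC(I)=P(c1ccccc1)(c1ccccc1)c1ccccc1
F3 | step 8 | (2R,3R,4S)-4-[(tert-butyldimethylsilyl)oxy]-2-[(1Z)-2-iodopenta-1,4-dien-1-yl]-2-methoxy-3-methylcyclopentan-1-one | C=CC/C(I)=C/[C@@]1(OC)C(=O)C[C@H](O[Si](C)(C)C(C)(C)C)[C@H]1C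
F4 | step 11 | (2Z)-2-({(2R,3R,4S)-4-[(tert-butyldimethylsilyl)oxy]-2-methoxy-3-methyl-6-oxooxan-2-yl}methylidene)-N-methoxy-N-methylpent-4-enamide | C=CC/C(=C/[C@@]1(OC)OC(=O)C[C@H](O[Si](C)(C)C(C)(C)C)[C@H]1C)C(=O)N(C)OC
F5 | step 11 | (2Z)-N-methoxy-2-{[(2S,3R)-2-methoxy-3-methyl-6-oxo-3,6-dihydro-2H-pyran-2-yl]methylidene}-N-methylpent-4-enamide | C=CC/C(=C/[C@@]1(OC)OC(=O)C=C[C@H]1C)C(=O)N(C)OC
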